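The readings were computed with made-up constants; scatter was added.

Slowness does not show in the earlier runs: in the grey run starting material reads 62.5 % at 3.00 min and 62.3 % at 25.0 min, against a scatter of 1 percentage point. So the reckoning for this flask is one of amounts, with the reagent as limiting reagent.

| setting | blue | grey | flask |
|---|---|---|---|
| starting material | 0.12 M | 0.12 M | 0.12 M |
| second substrate | 1 equiv | 1 equiv | 1.00 equiv |
| reagent | 0.25 equiv | 0.38 equiv | 0.500 equiv |
| free catalyst | 0.5 mol% | 0.5 mol% | 0.5 mol% |
| remark | run made earlier | run made earlier |  |
| time |  |  | 30 min |

| run | time / min | catalyst intermediate A / % | starting material / % | uncatalysed product / % | target / % |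
|---|---|---|---|---|---|
| blue | 6.00 | 1.7 | 76.5 | 1.9 | 22.6 |
| blue | 12.0 | 0.7 | 75.5 | 1.4 | 21.8 |
| blue | 20.0 | 1.1 | 76.5 | 3.0 | 22.1 |
| blue | 25.0 | 0.8 | 74.5 | 2.0 | 21.9 |
| grey | 3.00 | 0 | 62.5 | 4.4 | 33.9 |
| grey | 8.00 | 0.3 | 64.9 | 0.7 | 34.1 |
| grey | 15.0 | 2.0 | 62.5 | 3.1 | 32.8 |
| grey | 25.0 | 0 | 62.3 | 2.1 | 31.8 |

(each reading ± 1 percentage point)

1. the species that holds most of what was charged as starting material, at 30 min (uncatalysed product / starting material / catalyst intermediate A / target)
2. the largest share itself, whichever of these holds it, in percent of the starting material charged

- the earlier runs were read with a standard deviation of 1 points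

Taken one for one, the flask's 0.500 equiv of reagent leaves 50.0 % of the starting material. That is the large term, and what remains to reckon is a correction: the leak, the part of the reagent charged that removes no starting material. It is read in two ways, each on the mean of a run's four readings. The loss of starting material, 75.8 % left in blue and 63.1 % left in grey, gives a leak of 0.0300 and 0.0276. The products found, target plus uncatalysed product, give 0.0330 and 0.0599.

Blue's two values lie close, but grey's part, so the products way is the suspect: grey's three means fall short of the charge by 1.2 points. Catalyst intermediate A can hide no more than the loading, 0.5 mol%, and what is left of the gap is the size of the scatter, so neither way is thrown out. The middle of grey, the run nearer the flask, is the carried leak, 0.0438, the part of the reagent charged that removes no starting material. This reckoning therefore puts starting material in the flask at 52.2 %. That leaves 47.8 % for target and uncatalysed product together, less than the starting material.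

The forecast, holding that “the reaction stops when the reagent runs out”, named starting material at 51 %.

The flask gives starting material at 52.2 %, with target at 44.1 % and uncatalysed product at 3.62 %.

    starting material + free catalyst ⇌ catalyst intermediate A (K = 3.40 /M, k = 438 /M/s)
    reagent + catalyst intermediate A → free catalyst + target (k = 1050 /M/s)
    second substrate + free catalyst ⇌ catalyst intermediate B (K = 7.70 /M, k = 9.25 /M/s)
    reagent + catalyst intermediate B → free catalyst + second product (k = 22.3 /M/s)
    starting material + reagent → uncatalysed product (k = 0.0779 /M/s)
    2 second substrate → self-condensation product (k = 0.00571 /M/s)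

The flask's own leak comes to 0.0434, and its second product stands at 0.00269 M at 30.0 min, which is 4.48 % of the reagent charged. The neighbour charged with 4.00 equiv of second substrate holds the same reagent, so the carried leak gives it 52.2 % again. That neighbour ends at 56.8 % starting material and 37.4 % target, a leak of 0.136, larger than the carried one. Its second product, 0.00822 M, is 13.7 % of the reagent charged.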